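Number the carbocycle C1 (sorboyl carbon), C2 (ketone), C3, C4 (enol), C5 (O-bearing) and C6 (fusion CH), with lactone carbonyl C7 and amino carbon C8. The segment C7–C8(N,CH3)–C6–C1–C2 is then a buried (S)-2-methylglutamate whose N and C1 lie cis on the γ-lactone ring. The plan cuts C5–C6 and C2–C3 and reconnects N to C2. The precursor is therefore an unsaturated N-Boc 2-methylpyroglutamate esterified at C7 with the C3–C5 ketol. One base treatment closes the lactone by Michael addition and the carbocycle by enolate attack on the lactam carbonyl. This frees NHBoc and sets C5 and C6 from C8.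

Key step: step 7

Assumption: enantiopure (S)-2-methylglutamic acid, racemic 2-bromopentan-3-one, sorbic acid and mono-tert-butyl fumarate are taken as catalogue compounds. All 1,3-diones and triketones are drawn as one enol tautomer, and anionic intermediates are drawn protonated.

Structure check: the target SMILES reads C5 = S, C6 = R, C8 = S. N, C1 and C4 sit on one face of the γ-lactone ring; the C5 methyl, C6–H and the C8 methyl sit on the other. C8 has the spatial arrangement of (S)-2-methylglutamic acid, so 1, 10 and 13 are stereochemically consistent with 23.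

Design choices:
- **Order of events.** The lactam is dehydrogenated before any ketone is present, because a ketone would be enolised and selenenylated in preference to the lactam. A temporary allyl ester carries the acid through this stage.
- **Ketol ester.** It is made by carboxylate alkylation with the α-bromoketone, so the hindered C7 acid needs no activation and no isomerisable acyloin is handled.
- **Boc.** It is kept on nitrogen because it acidifies C1–H, activates C6 and C2, shields C2 from external nucleophiles, stabilises the departing nitrogen anion and survives strong base.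
- **Fumarate.** It enters as its tert-butyl ester, so the last step is acidic and not hydrolytic.

Step 1
Reactants: 1 (S)-2-methylglutamic acid
Product: 2 (S)-2-methylpyroglutamic acid [(2S)-2-methyl-5-oxopyrrolidine-2-carboxylic acid]
Conditions: H2O, 130 °C (sealed vessel); evaporate
Reagents that add atoms: none
Why: Thermal lactamisation of a glutamic acid (N closes onto C2 with loss of water) is a standard cyclodehydration, is helped by the geminal substitution at C8, and cannot racemise the quaternary centre.

Step 2
Reactants: 2 (S)-2-methylpyroglutamic acid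
Product: 3 allyl (2S)-2-methyl-5-oxopyrrolidine-2-carboxylate
Conditions: allyl bromide, KHCO3, DMF, rt
Reagents that add atoms: allyl bromide, C=CCBr
Why: Carboxylate O-alkylation (SN2) takes place at oxygen and so is indifferent to the crowding at C8, bicarbonate leaves the lactam NH alone, and allyl is chosen because it can be removed in step 5 without acid, hydroxide or hydrogen.

Step 3
Reactants: 3 allyl (2S)-2-methyl-5-oxopyrrolidine-2-carboxylate
Product: 4 2-allyl 1-tert-butyl (2S)-2-methyl-5-oxopyrrolidine-1,2-dicarboxylate
Conditions: Boc2O, DMAP (cat.), MeCN, rt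
Reagents that add atoms: di-tert-butyl dicarbonate, CC(C)(C)OC(=O)OC(=O)OC(C)(C)C
Why: DMAP-catalysed N-acylation of a lactam with Boc2O is routine and gives the imide-type carbamate that acidifies C1–H for step 4, activates C6 and C2 for step 7 and tolerates the strong base of step 9.

Step 4
Reactants: 4 2-allyl 1-tert-butyl (2S)-2-methyl-5-oxopyrrolidine-1,2-dicarboxylate
Product: 7 2-allyl 1-tert-butyl (2S)-2-methyl-5-oxo-2,5-dihydropyrrole-1,2-dicarboxylate, via 4-phenylselanyl lactam 5 (not isolated), via selenoxide 6 (not isolated)
Conditions: LiN(SiMe3)2, THF, −78 °C; PhSeCl, −78 °C; then AcOH (0.2 equiv), 30% aq. H2O2, 0 °C → rt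
Reagents that add atoms: benzeneselenenyl chloride, Cl[Se]c1ccccc1 (Se and phenyl are held only in 5 and 6); hydrogen peroxide, OO (oxygen is held only in 6)
Why: Enolate selenenylation followed by selenoxide syn-elimination is the standard dehydrogenation of N-Boc pyroglutamates, and it is placed before the ketone-bearing ester is introduced so that C1–H is the only enolisable position, while quaternary C8 rules out racemisation and aromatisation to a pyrrole.

Step 5
Reactants: 7 2-allyl 1-tert-butyl (2S)-2-methyl-5-oxo-2,5-dihydropyrrole-1,2-dicarboxylate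
Product: 8 (2S)-1-(tert-butoxycarbonyl)-2-methyl-5-oxo-2,5-dihydropyrrole-2-carboxylic acid
Conditions: Pd(PPh3)4 (5 mol %), PhNHMe, THF, rt
Reagents that add atoms: none
Why: Tsuji–Trost-type deallylation passes the allyl group through a π-allylpalladium complex to the weakly basic, weakly nucleophilic N-methylaniline, so the Boc group, the imide carbonyl and the hindered C6=C1 acceptor should be left intact.

Step 6
Reactants: 8 (2S)-1-(tert-butoxycarbonyl)-2-methyl-5-oxo-2,5-dihydropyrrole-2-carboxylic acid; 9 2-bromopentan-3-one (racemic)
Product: 10 3-oxopentan-2-yl (2S)-1-(tert-butoxycarbonyl)-2-methyl-5-oxo-2,5-dihydropyrrole-2-carboxylate (both epimers at the ester carbinol carbon C5)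
Conditions: KHCO3, DMF, rt
Reagents that add atoms: none
Why: SN2 displacement of an α-bromoketone by a carboxylate (the phenacyl-ester type of esterification) needs no activation of the neopentyl-like C7 acid and avoids the free ketol with its tendency to isomerise, bicarbonate is too weak to enolise 10, and the C5 epimer mixture is harmless because C5 is planarised in step 7.

Step 7
Reactants: 10 3-oxopentan-2-yl (2S)-1-(tert-butoxycarbonyl)-2-methyl-5-oxo-2,5-dihydropyrrole-2-carboxylate
Product: 13 tert-butyl N-[(3S,3aR,7aS)-7-hydroxy-3,6,7a-trimethyl-2,5-dioxo-2,3,3a,4,5,7a-hexahydro-1-benzofuran-3-yl]carbamate (des-sorboyl core; C5 S C6 R C8 S), via Michael adduct 11 (not isolated), via bridged alkoxide 12 (not isolated)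
Conditions: KOtBu (1.2 equiv), THF–tBuOH (4:1), 0.02 M, −30 °C → rt; then 1 M HCl (pH 3)
Reagents that add atoms: none
Why: Proposed new method: tert-butoxide equilibrates the ketone enolates of 10, and the more substituted, acyloxy-stabilised C5 enolate adds to C6 of the Boc-activated unsaturated lactam, forming C5–C6 and the γ-lactone ring (5-exo-trig, enolate C=C outside the new ring) and giving 11 once tBuOH has protonated the C1 enolate. Re-enolisation toward C3 lets C3 attack the imide-type carbonyl C2 (6-exo-trig, enolate C=C inside the new ring), forming C2–C3 and the carbocycle through the azabicyclo[3.2.1]octane alkoxide 12, which ejects the carbamate-stabilised nitrogen anion; proton transfer to that anion leaves the 1,3-dione enolate as the thermodynamic sink. The closest known reaction types are consecutive Michael–Claisen annulations to cyclohexane-1,3-diones and the opening of N-Boc lactams by enolates, but a lactam acting as both Michael acceptor and acyl donor in one cascade is untested. C6 is set by C8, because the short tether C8–C7–O–C5 can deliver C5 only to the lactam face that carries C7, which leaves N and C1 cis on the lactone ring. C5 is set by selection: only the adduct whose propionyl group lies over the lactam ring brings C3 within reach of C2 (a potassium bridge between the enolate oxygen and the C2 oxygen should also favour it kinetically), and the other epimer must return by retro-Michael cleavage under the equilibrating conditions. The step needs 1,4- over 1,2-attack and productive use of both enolates: the bulky Boc group and quaternary C8 shield C2, the carbamate carbonyl and C7 from the first enolate, and the competing shift of the C7 acyl group onto C3 would require a geometrically disfavoured 5-(enolendo)-exo-trig closure.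

Step 8
Reactants: 14 sorbic acid [(2E,4E)-hexa-2,4-dienoic acid]
Product: 16 (2E,4E)-N-methoxy-N-methylhexa-2,4-dienamide, via sorboyl imidazole 15 (not isolated)
Conditions: CDI, CH2Cl2, rt; then MeNH(OMe)·HCl, rt
Reagents that add atoms: N,O-dimethylhydroxylamine hydrochloride, CNOC.Cl; 1,1'-carbonyldiimidazole, O=C(n1ccnc1)n1ccnc1 (imidazolyl is held only in 15)
Why: Activation as the acyl imidazole and aminolysis is the routine Weinreb amide synthesis and leaves the (2E,4E)-diene geometry untouched.

Step 9
Reactants: 13 des-sorboyl N-Boc core; 16 (2E,4E)-N-methoxy-N-methylhexa-2,4-dienamide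
Product: 18 tert-butyl N-[(3S,3aR,4Z,7aS)-7-hydroxy-4-[(2E,4E)-1-hydroxyhexa-2,4-dienylidene]-3,6,7a-trimethyl-2,5-dioxo-2,3,3a,4,5,7a-hexahydro-1-benzofuran-3-yl]carbamate, via hemiaminal adduct 17 (not isolated)
Conditions: LiN(iPr)2 (3.3 equiv), THF–DMPU, −78 → −20 °C; 16, −78 → −20 °C; then 1 M HCl (pH 3), 0 °C
Reagents that add atoms: none
Why: Three equivalents of base remove the enol OH, the carbamate NH and one C1–H, the resulting cross-conjugated dienediolate reacts at its most basic terminus C1 as in the classical γ-acylation of 1,3-dicarbonyl dianions, and the chelated Weinreb adduct 17 holds until the quench so that neither over-addition nor proton transfer from the acidic triketone can intervene, C1 ending up sp2 in the enol so that no stereocentre is created.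

Step 10
Reactants: 18 N-Boc sorboyl core
Product: 19 trifluoroacetate salt of the C8 amine [(3S,3aR,4Z,7aS)-3-amino-7-hydroxy-4-[(2E,4E)-1-hydroxyhexa-2,4-dienylidene]-3,6,7a-trimethyl-3a,4-dihydro-1-benzofuran-2,5(3H,7aH)-dione·CF3CO2H]
Conditions: TFA–CH2Cl2 (1:4), 0 °C → rt; evaporate
Reagents that add atoms: trifluoroacetic acid, OC(=O)C(F)(F)F
Why: Acidolysis of the tert-butyl carbamate spares lactone, enols and diene, and isolating the amine as its salt keeps nitrogen from adding back to C2 across the concave face.

Step 11
Reactants: 19 amine trifluoroacetate; 20 mono-tert-butyl fumarate [(E)-4-tert-butoxy-4-oxobut-2-enoic acid]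
Product: 22 sorbicillactone A tert-butyl ester, via acid chloride 21 (not isolated)
Conditions: 20, Me2C=C(Cl)NMe2, CH2Cl2, 0 °C; then 19, 2,6-lutidine, 0 °C → rt; aq. NaHCO3 wash, then acidify (KHSO4)
Reagents that add atoms: 1-chloro-N,N,2-trimethylprop-1-en-1-amine, CC(C)=C(Cl)N(C)C (chlorine is held only in 21)
Why: Acylation of an amine by an acid chloride, here generated under neutral conditions by the α-chloroenamine so that the tert-butyl ester survives, is the most forcing standard method for a hindered α-tertiary amine, and any enol ester formed on the triketone is a labile vinylogous anhydride that the bicarbonate wash should cleave.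

Step 12
Reactants: 22 sorbicillactone A tert-butyl ester
Product: 23 sorbicillactone A
Conditions: TFA–CH2Cl2 (1:2), 0 °C → rt
Reagents that add atoms: none
Why: Acidolysis of the tert-butyl ester releases the acid without the hydroxide that a methyl ester would demand and that would endanger the lactone, the fumaramide and the β-triketone, and no stereocentre is touched.

Compound list

1 | (S)-2-methylglutamic acid | OC(=O)[C@@](C)(N)CCC(=O)O | starting material
2 | (2S)-2-methyl-5-oxopyrrolidine-2-carboxylic acid | OC(=O)[C@@]1(C)NC(=O)CC1 | intermediate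
3 | allyl (2S)-2-methyl-5-oxopyrrolidine-2-carboxylate | C=CCOC(=O)[C@@]1(C)NC(=O)CC1 | intermediate
4 | 2-allyl 1-tert-butyl (2S)-2-methyl-5-oxopyrrolidine-1,2-dicarboxylate | C=CCOC(=O)[C@@]1(C)N(C(=O)OC(C)(C)C)C(=O)CC1 | intermediate
5 | 2-allyl 1-tert-butyl (2S)-2-methyl-5-oxo-4-(phenylselanyl)pyrrolidine-1,2-dicarboxylate, both C1 epimers | C=CCOC(=O)[C@@]1(C)N(C(=O)OC(C)(C)C)C(=O)C([Se]c2ccccc2)C1 | intermediate
6 | selenoxide of 5 (4-benzeneseleninyl lactam) | C=CCOC(=O)[C@@]1(C)N(C(=O)OC(C)(C)C)C(=O)C([Se](=O)c2ccccc2)C1 | intermediate
7 | 2-allyl 1-tert-butyl (2S)-2-methyl-5-oxo-2,5-dihydropyrrole-1,2-dicarboxylate | C=CCOC(=O)[C@@]1(C)N(C(=O)OC(C)(C)C)C(=O)C=C1 | intermediate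
8 | (2S)-1-(tert-butoxycarbonyl)-2-methyl-5-oxo-2,5-dihydropyrrole-2-carboxylic acid | OC(=O)[C@@]1(C)N(C(=O)OC(C)(C)C)C(=O)C=C1 | intermediate
9 | 2-bromopentan-3-one (racemic) | CCC(=O)C(C)Br | starting material
10 | 3-oxopentan-2-yl (2S)-1-(tert-butoxycarbonyl)-2-methyl-5-oxo-2,5-dihydropyrrole-2-carboxylate, both C5 epimers | CCC(=O)C(C)OC(=O)[C@@]1(C)N(C(=O)OC(C)(C)C)C(=O)C=C1 | intermediate
11 | cis-fused γ-lactone/N-Boc-γ-lactam Michael adduct (C5 S, C6 R, C8 S), propionyl on C5 lying over the lactam ring | CCC(=O)[C@@]1(C)OC(=O)[C@@]2(C)N(C(=O)OC(C)(C)C)C(=O)C[C@@H]12 | intermediate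
12 | bridged tetrahedral adduct: C2 bears OH, N-Boc, C1 and C3; 6-azabicyclo[3.2.1]octane core spanning the γ-lactone; C3 configuration open | O[C@]12C[C@H]3[C@](C)(OC(=O)[C@@]3(C)N1C(=O)OC(C)(C)C)C(=O)C2C | intermediate
13 | tert-butyl N-[(3S,3aR,7aS)-7-hydroxy-3,6,7a-trimethyl-2,5-dioxo-2,3,3a,4,5,7a-hexahydro-1-benzofuran-3-yl]carbamate | C1C(=O)C(C)=C(O)[C@@]2(C)OC(=O)[C@@](C)(NC(=O)OC(C)(C)C)[C@@H]12 | intermediate
14 | sorbic acid | C/C=C/C=C/C(=O)O | starting material
15 | (2E,4E)-1-(imidazol-1-yl)hexa-2,4-dien-1-one | C/C=C/C=C/C(=O)n1ccnc1 | intermediate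
16 | (2E,4E)-N-methoxy-N-methylhexa-2,4-dienamide | C/C=C/C=C/C(=O)N(C)OC | intermediate
17 | Weinreb tetrahedral adduct at C1 (C1 and hemiaminal carbon configuration open) | C/C=C/C=C/C(O)(N(C)OC)C1C(=O)C(C)=C(O)[C@@]2(C)OC(=O)[C@@](C)(NC(=O)OC(C)(C)C)[C@@H]12 | intermediate
18 | N-Boc sorboyl core (H-bonded exocyclic enol, C5 S, C6 R, C8 S) | C/C=C/C=C/C(O)=C1/C(=O)C(C)=C(O)[C@@]2(C)OC(=O)[C@@](C)(NC(=O)OC(C)(C)C)[C@@H]12 | intermediate
19 | trifluoroacetate salt of the C8 amine | C/C=C/C=C/C(O)=C1/C(=O)C(C)=C(O)[C@@]2(C)OC(=O)[C@@](C)(N)[C@@H]12.OC(=O)C(F)(F)F | intermediate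
20 | mono-tert-butyl fumarate | CC(C)(C)OC(=O)/C=C/C(=O)O | starting material
21 | tert-butyl (E)-4-chloro-4-oxobut-2-enoate | CC(C)(C)OC(=O)/C=C/C(=O)Cl | intermediate
22 | sorbicillactone A tert-butyl ester | C/C=C/C=C/C(O)=C1/C(=O)C(C)=C(O)[C@@]2(C)OC(=O)[C@@](C)(NC(=O)/C=C/C(=O)OC(C)(C)C)[C@@H]12 | intermediate
23 | sorbicillactone A | C/C=C/C=C/C(O)=C1/C(=O)C(C)=C(O)[C@@]2(C)OC(=O)[C@@](C)(NC(=O)/C=C/C(=O)O)[C@@H]12 | target

Total step count: 12. Longest linear sequence: 11 (steps 1–7 and 9–12, from 1).

Steps most likely to fail

**1. Step 7.**
- The crowded Michael equilibrium may favour the open ester, or drain into the C5 epimer that cannot cyclise.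
- The strained bridged adduct may revert faster than it expels nitrogen.
- The C7 acyl group may shift across the enediolate and scramble the ketol.
- tert-Butoxide may open the imide.

The fallback sets out from 10 and comes back at 13, with each bond made by a known reaction.
- Cs2CO3 in MeCN at rt should stop after the intramolecular Michael addition. The cis-fused lactone–lactam 11 is then isolated, and its C5 epimer is returned to the equilibration.
- Catalytic NaOMe in MeOH at 0 °C opens the N-Boc lactam at C2, a standard alcoholysis of an acyl carbamate. This gives methyl 2-[(2S,3R,4S)-4-(tert-butoxycarbonylamino)-2,4-dimethyl-5-oxo-2-propanoyloxolan-3-yl]acetate F1.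
- KOtBu in THF cyclises this unstrained δ-keto ester by the classical Dieckmann-type Claisen route to cyclohexane-1,3-diones, giving 13.

**2. Step 9.** The strongly basic C1 carbanion may take a proton from the terminal methyl group of 16 instead of adding to its carbonyl. The Weinreb amide may also react too slowly at temperatures the trilithio species tolerates.

The fallback sets out from 13 and comes back at 18.
- The same trilithio species is quenched at −78 °C with (2E,4E)-hexa-2,4-dienal, an electrophile that adds faster than it is deprotonated. This gives the C1 aldol adduct F2 as a mixture at C1 and the carbinol carbon.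
- MnO2 in CH2Cl2 oxidises the dienylic alcohol.
- Enolisation of the resulting triketone erases both centres and gives 18.

**3. Step 11.** Acylation of the hindered α-tertiary amine may be so slow that enol O-acylation and decay of the acid chloride take over.

The fallback sets out from 19 and comes back at 23; it needs no ester protecting group and skips step 12.
- Slim, strained maleic anhydride (iPr2NEt, THF, rt) acylates nitrogen to give the (Z)-maleamic acid F3.
- Thiyl-radical addition–elimination (catalytic PhSSPh, visible light, CH2Cl2) turns the Z alkene into the more stable E alkene. The (2E,4E)-diene already sits at its thermodynamic geometry.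

Further compounds

F1 | step 7 | methyl 2-[(2S,3R,4S)-4-(tert-butoxycarbonylamino)-2,4-dimethyl-5-oxo-2-propanoyloxolan-3-yl]acetate | CCC(=O)[C@@]1(C)OC(=O)[C@@](C)(NC(=O)OC(C)(C)C)[C@H]1CC(=O)OC
F2 | step 9 | C1 aldol adduct of 13 with (2E,4E)-hexa-2,4-dienal (C1 and carbinol configuration open) | C/C=C/C=C/C(O)C1C(=O)C(C)=C(O)[C@@]2(C)OC(=O)[C@@](C)(NC(=O)OC(C)(C)C)[C@@H]12
F3 | step 11 | (Z)-maleamic acid isomer of sorbicillactone A | C/C=C/C=C/C(O)=C1/C(=O)C(C)=C(O)[C@@]2(C)OC(=O)[C@@](C)(NC(=O)/C=C\C(=O)O)[C@@H]12
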